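The data were generated by integration from invented constants.

1. Divide the rate of Q + Z -> G + L by the rate of J + Z -> G + Q, so that cZ and time drop out. These flasks are the ones to judge:

| flask | J | Z | G | remark | time |
|---|---|---|---|---|---|
| gamma | 0.42 M | 0.53 M | 0.21 M | run made earlier |  |
| eta | 0.42 M | 1 M | 0.21 M | run made earlier |  |
| south | 0.42 M | 0.420 M | 0.210 M |  | 1.0 h |
| north | 0.42 M | 0.840 M | 0.210 M |  | 1.0 h |

| run | time / min | Q / % | J / % |
|---|---|---|---|
| gamma | 3.00 | 56.4 | 41.1 |
| gamma | 6.00 | 73.4 | 23.5 |
| gamma | 12.0 | 82.0 | 11.9 |
| gamma | 20.0 | 82.9 | 5.3 |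
| gamma | 40.0 | 83.0 | 2.4 |
| eta | 8.00 | 82.0 | 2.1 |
| eta | 15.0 | 70.9 | 1.0 |
| eta | 25.0 | 58.0 | 0 |
| eta | 30.0 | 50.7 | 1.3 |
| eta | 40.0 | 44.1 | 0.2 |

(scatter of a reading: 1 percentage point)

- which of these holds the largest part of the J at the end of south (J / L / Q)
- which of these holds the largest part of the J at the end of north (J / L / Q)
- amount of Q at the end of north, in percent of the J charged

- for Q the X are counted in
- as a solid, counted per litre of solution: X
- what was read earlier has a scatter of 1 percentage point, one standard deviation
- steps under discussion: Q + Z -> G + L; Z -> E; J + Z -> G + Q; X <-> Q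

2. Get the first constant from gamma at 6.00 min. Take J left and Z left (charge, minus J lost, minus L made) and apply the second-order law for unequal charges: 0.685 /M/min.

3. Get the second constant from eta between 15.0 min and 40.0 min, where J reads about 1.0% or less and cZ minus cQ holds steady: 0.0453 /M/min.

4. Form S, the selectivity factor, the first constant over the second: 15.1. The second rate over the first is then cQ/(S cJ), read from the two runs with their scatter. It reaches one when cJ is cQ/S, so my reckoning has the first exchange leading until J is near 6.62% of its charge.

5. South has Z level with J. Each L made leaves one J over, so I expect J and L to stop roughly level, with Q holding the rest.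

6. North starts with a J half-life of 1.21 min, short against 1.0 h. Treat that exchange as instant: cZ equals cQ, and 1/cQ climbs at the second constant. My reckoning gives Q 46.7% and L 53.3%.

7. The forecast says Q for south, L for north and 47%, close to mine, on the grounds that “A small Z loss or crystals would nudge Q up”.

    Q + Z → G + L (k = 8.67 × 10⁻⁴ /M/s)
    Z → E (k = 3.59 × 10⁻⁵ /s)
    J + Z → G + Q (k = 0.0135 /M/s)
    X ⇌ Q, rate k4*(cs4 - [Q]) while solid is left; crystals form when [Q] > cs4 (solubility = 0.310 M, k = 0.256 /s)

North gives 46.5% of Q, with L holding the largest part, as forecast. North ends with X at 0% and E at 0.0353 M, which is 4.21% of the Z charged. Now take a neighbour flask, which is north with 1.7 M of J and so 0.494 equiv of Z. Dissolved Q is Q minus X there, so at its end the second rate stands at 2.35% of the first, and that neighbour flask holds L at 0.690%.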